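## Analysis of the target

The target 21 is a flavone, a 2-aryl-4H-chromen-4-one in which the benzo ring A (C4a, C5 to C8, C8a) is fused to the pyranone ring C (O1, C2, C3, C4) and C2 carries the aryl ring B. It has no stereocentre, so the whole problem is one of regiochemistry and of telling seven oxygen substituents apart. Ring A is fully substituted, with hydroxyls on C5 and C7 alternating with methoxyls on C6 and C8, and ring B carries a catechol at C3'/C4' next to a methoxyl at C5'. The free catechol and the electron-rich ring A oxidise easily in air under base, and the enone of ring C can be opened by hard nucleophiles. The three methyl ethers must survive whatever frees the four hydroxyls, so those hydroxyls travel as benzyl ethers and are released last by neutral hydrogenolysis. The difficulty is the hexasubstituted ring A: classical acylation of a phenol would need a pentaoxygenated benzene, which is neither cheap nor stable. The strategy rests on the fact that C8a carries O1, its neighbour C4a carries the C4 carbonyl and C5 beside C4a carries oxygen, so that a benzyne across C4a–C8a with an alkoxy group on C5 is polarised to take an oxygen nucleophile at C8a and an acyl group at C4a, both of which a carboxylic acid delivers. C8 is left as C–H in the aryne so that only one oxygen flanks the triple bond, and it takes its methoxyl later as the only C–H of ring A.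

## Retrosynthetic reasoning

**21 from 20.** The four O–benzyl bonds are cut last. All four free hydroxyls of 21 are then masked by one group that reduction removes while the methyl ethers stay, so no selective dealkylation is ever needed. The forward step must cleave four benzyl ethers without reducing the C2–C3 double bond.

**20 from 19 and 18.** The C8–OMe bond is cut next, through the C8 bromide 19 back to the C8–H flavone 18. It is cut here and not carried through the ring construction because a C8 oxygen would put a second alkoxy flank on the aryne and destroy its polarisation. In 18, C8 is the only C–H of ring A. It lies ortho to O1 and to the C7 oxygen and para to the C5 oxygen, so electrophilic bromination should find it, and copper-mediated methoxylation then exchanges bromine for methoxide.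

**18 from 10 and 15.** This is the central disconnection. Three bonds are cut: C8a–O1, C4a–C4 and O1–C2. Ring A becomes the silylaryl triflate 10, the precursor of aryne 16. O1, C4, C3, C2 and ring B come from the arylpropiolic acid 15. Cutting here lets both halves be made from trioxygenated benzenes whose oxygen patterns already match the target. The forward reaction must add the carboxylate oxygen to the aryne carbon far from the C5 oxygen, move the acyl group to the neighbouring carbon to give the 2-acylphenoxide 17, and close ring C by conjugate addition.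

**10 from 7 and 6.** The C–Si bond and the triflate are cut back to the ortho-bromophenol 7. Silicon reaches carbon by an O-to-C shift from the silyl ether 8 through the phenoxide 9, which is then sulfonylated. Bromide 7 comes from phenol 6. Because 6 is symmetric, its two ring C–H positions are equivalent and only one monobromide can form.

**6 from 4, 3, 2 and 1.** The phenolic C–O bond of 6 is cut to the aldehyde 4 through the formate 5 (peracid oxidation with aryl migration). Aldehyde 4 is traced through alcohol 3 and ester 2 to acid 1. In 1, the methoxyl between two hydroxyls is exactly the C5/C6/C7 pattern of ring A, so the only methyl ether of this fragment is bought, not made.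

**15 from 14, 13, 12 and 11.** The bond between the alkyne and the carboxyl carbon is cut to the acetylide 14. This comes from the dibromoalkene 13, and that from aldehyde 12, the dibenzyl ether of 11. Compound 11 already has the ring B pattern: two adjacent hydroxyls next to one methoxyl.

## Alternatives that were turned down

**Alternative 1:** Ring A is built last by cutting C5–C6. The precursor is the pyranone keto ester A2, which carries a methyl ester on the future C4a and a 1,3-dimethoxy-2-oxopropyl chain on the future C8a. Base would form the enolate at the methoxymethyl terminus (future C6). It attacks the ester carbonyl, the ester alkoxy group is lost, and the ring aromatises to the 5,7-dihydroxyflavone A1.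
- For: every ring A substituent is placed by construction. The two methoxyls arrive on the chain, the two hydroxyls arise from carbonyls, ring A needs no protecting group, and one hydrogenolysis of the ring B benzyl ethers finishes the synthesis. On these points it is stronger than the chosen route, which needs three steps after its key step and a selective bromination.
- Against: the most acidic site of A2 is the methine between the pyranone and the ketone (future C8), not the terminus that must react. The 3-acyl-4-pyranone is a strong conjugate acceptor that alkoxide bases tend to open. A2 itself needs a long linear sequence with no aromatic feedstock to lean on.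
- Comparison: the chosen route offers two fragments made from cheap trioxygenated benzenes in six and three steps, and it places its risk in a single step with a close known analogue.

**Alternative 2:** The C5–O and C7–O bonds are cut. Sodium benzyl oxide A5 would displace both fluorides of the difluoroflavone A4 by nucleophilic aromatic substitution to give A3, which is the same compound as 20 of the chosen route. No ring closes.
- For: C5 and C7 are ortho and para to the carbon bearing the C4 carbonyl, so both anionic adducts are stabilised, and fluoride is the best leaving group for this mechanism. The step lands one hydrogenolysis from the target without any substitution at C8. In its endgame it is shorter and cleaner than the chosen route.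
- Against: ring A of A4 also carries two methoxyls and O1, which slow the substitution, and each fluorine is hindered by its neighbours. The second displacement is slower than the first, and forcing conditions with the alkoxide A5 invite attack at C2 and opening of ring C. A4 needs a ring A block with two fluorines and two methoxyls in alternation, which is not purchasable and has regiochemical problems of its own.
- Comparison: the chosen route starts from purchasable arenes that already carry the right oxygens.

**Alternative 3:** C4a–C4, C4–C3 and O1–C2 are cut, and C4 is supplied as a one-carbon unit. The iodoresorcinol A7, carbon monoxide A9 and the ring B alkyne A8 would combine under zerovalent palladium in a secondary amine to give the 5-hydroxyflavone A6.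
- For: it is the most convergent of the four plans. A7 is symmetric, so either hydroxyl may close the ring. All ring A oxygens are in place, A8 is one step shorter than acid 15, and only hydrogenolysis follows. In step count after the key step it beats the chosen route.
- Against: A7 is a pentaoxygenated, air-sensitive iodophenol whose C–I bond sits between two hydroxyls on a very electron-rich ring. Oxidative addition and insertion of A9 should therefore be slow. Direct coupling of A7 with A8 without uptake of A9, and 5-exo closure, can compete. Making A7 needs the pentaoxygenated benzene that the chosen plan avoids.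
- Comparison: the chosen route needs no pentaoxygenated arene and no gaseous reagent such as A9, and the regiochemistry of its key step follows from one substituent.

Key step: step 10

Assumption: 1 and 11 are taken to be purchasable. Benzyl is used for every hydroxyl that is free in the target because hydrogenolysis removes it and leaves the three methyl ethers.

## Route

Step 1
Reactants: 1 3,5-dihydroxy-4-methoxybenzoic acid
Product: 2 benzyl 3,5-bis(benzyloxy)-4-methoxybenzoate
Conditions: BnBr (3.3 equiv), K2CO3, DMF, 60 °C
Reagents that add atoms: benzyl bromide, BrCc1ccccc1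
Why: Williamson alkylation of both phenols and of the carboxylate under carbonate base; full benzylation avoids differentiating the acid, and the benzyl ester is reduced away in step 2.

Step 2
Reactants: 2 benzyl 3,5-bis(benzyloxy)-4-methoxybenzoate
Product: 3 [3,5-bis(benzyloxy)-4-methoxyphenyl]methanol
Conditions: LiAlH4, THF, 0 °C to rt
Reagents that add atoms: none
Why: Hydride reduction of the ester to the primary benzylic alcohol; aryl benzyl and methyl ethers are inert to LiAlH4.

Step 3
Reactants: 3 [3,5-bis(benzyloxy)-4-methoxyphenyl]methanol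
Product: 4 3,5-bis(benzyloxy)-4-methoxybenzaldehyde
Conditions: MnO2 (activated, excess), CH2Cl2, rt
Reagents that add atoms: none
Why: Activated MnO2 oxidises benzylic alcohols to aldehydes and stops there; the ethers are untouched.

Step 4
Reactants: 4 3,5-bis(benzyloxy)-4-methoxybenzaldehyde
Product: 6 3,5-bis(benzyloxy)-4-methoxyphenol, via 3,5-bis(benzyloxy)-4-methoxyphenyl formate 5 (not isolated)
Conditions: mCPBA, CH2Cl2, 0 °C to rt; then K2CO3 (cat.), MeOH, rt
Reagents that add atoms: 3-chloroperbenzoic acid, OOC(=O)c1cccc(Cl)c1
Why: Baeyer–Villiger (Dakin-type) oxidation: in the peracid adduct the electron-rich trialkoxyaryl group should migrate in preference to hydride, and the formate 5 is methanolysed under mild base to the symmetric phenol.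

Step 5
Reactants: 6 3,5-bis(benzyloxy)-4-methoxyphenol
Product: 7 3,5-bis(benzyloxy)-2-bromo-4-methoxyphenol
Conditions: NBS (1.0 equiv), CH2Cl2, −78 to 0 °C
Reagents that add atoms: N-bromosuccinimide, O=C1CCC(=O)N1Br
Why: Electrophilic aromatic bromination ortho to the free phenol; the two ring C–H positions of 6 are equivalent by symmetry, so one equivalent at low temperature should give a single monobromide.

Step 6
Reactants: 7 3,5-bis(benzyloxy)-2-bromo-4-methoxyphenol
Product: 10 3,5-bis(benzyloxy)-4-methoxy-2-(trimethylsilyl)phenyl trifluoromethanesulfonate, via aryl trimethylsilyl ether 8 (not isolated), via lithium 2-(trimethylsilyl)phenoxide 9 (not isolated)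
Conditions: HMDS, THF, 70 °C, then evaporation; n-BuLi, THF, −100 to −78 °C; Tf2O, −100 °C to rt
Reagents that add atoms: hexamethyldisilazane, C[Si](C)(C)N[Si](C)(C)C; trifluoromethanesulfonic anhydride, O=S(=O)(OS(=O)(=O)C(F)(F)F)C(F)(F)F
Why: O-silylation, then bromine–lithium exchange triggers the 1,3 O-to-C silyl shift (retro-Brook rearrangement) to phenoxide 9, which Tf2O traps; this is the standard one-flask entry to 2-(trimethylsilyl)aryl triflates and puts silicon between the triflate and a benzyloxy group.

Step 7
Reactants: 11 3,4-dihydroxy-5-methoxybenzaldehyde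
Product: 12 3,4-bis(benzyloxy)-5-methoxybenzaldehyde
Conditions: BnBr (2.3 equiv), K2CO3, DMF, 60 °C
Reagents that add atoms: benzyl bromide, BrCc1ccccc1
Why: Williamson ether synthesis on both catechol hydroxyls; the aldehyde is stable to K2CO3.

Step 8
Reactants: 12 3,4-bis(benzyloxy)-5-methoxybenzaldehyde
Product: 13 1,2-bis(benzyloxy)-5-(2,2-dibromoethenyl)-3-methoxybenzene
Conditions: CBr4, PPh3, Zn, CH2Cl2, rt
Reagents that add atoms: carbon tetrabromide, BrC(Br)(Br)Br
Why: First stage of the Corey–Fuchs reaction in its zinc variant: the dibromomethylene ylide converts the aldehyde into the 1,1-dibromoalkene by Wittig olefination.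

Step 9
Reactants: 13 1,2-bis(benzyloxy)-5-(2,2-dibromoethenyl)-3-methoxybenzene
Product: 15 3-[3,4-bis(benzyloxy)-5-methoxyphenyl]prop-2-ynoic acid, via lithium arylethynide 14 (not isolated)
Conditions: n-BuLi (2.2 equiv), THF, −78 °C; CO2, −78 °C to rt; aq. HCl
Reagents that add atoms: carbon dioxide, O=C=O
Why: Second stage of the Corey–Fuchs reaction: bromine–lithium exchange and Fritsch–Buttenberg–Wiechell rearrangement give the alkyne, the second equivalent of n-BuLi forms acetylide 14, and carboxylation followed by acidification gives the propiolic acid.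

Step 10
Reactants: 10 3,5-bis(benzyloxy)-4-methoxy-2-(trimethylsilyl)phenyl trifluoromethanesulfonate; 15 3-[3,4-bis(benzyloxy)-5-methoxyphenyl]prop-2-ynoic acid
Product: 18 5,7-bis(benzyloxy)-2-[3,4-bis(benzyloxy)-5-methoxyphenyl]-6-methoxy-4H-chromen-4-one, via 3,5-bis(benzyloxy)-4-methoxybenzyne 16 (not isolated), via caesium 2-(arylpropynoyl)phenoxide 17 (not isolated)
Conditions: CsF (4 equiv), 10 (1.5 equiv), THF, 125 °C, sealed tube
Reagents that add atoms: none
Why: Fluoride attacks silicon of 10, triflate leaves, and aryne 16 forms with a single oxygen flank, the benzyloxy group destined for C5. The caesium carboxylate of 15 adds through oxygen to the aryne carbon remote from that group (future C8a), which the distortion of a 3-alkoxybenzyne makes the more electrophilic end, and the charge lands on the carbon next to the C–O bond (future C4a), where induction stabilises it. This aryl anion attacks the neighbouring ester carbonyl through a four-membered alkoxide that opens to the 2-acylphenoxide 17, so the aryne has inserted into the acyl C–O bond in the manner of an anionic Fries shift. Phenoxide 17 closes ring C by 6-endo-dig conjugate addition of O1 to the ynone carbon C2, and the vinyl anion takes the proton that the acid gave to fluoride. The closest known reaction type is the fluoride-induced insertion of arynes into the C–O bond of carboxylic acids to give 2-hydroxyaryl ketones, which with arylpropiolic acids runs on to flavones. No stereocentre is formed. The step needs three selectivities: oxygen at C8a and acyl at C4a, secured by the single alkoxy flank with C8 kept as C–H; acyl transfer ahead of protonation, secured by the aprotic hot medium in which the only proton is the one the acid brings; and 6-endo over 5-exo closure, favoured by the soft conjugate addition to the ynone in an aprotic solvent.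

Step 11
Reactants: 18 5,7-bis(benzyloxy)-2-[3,4-bis(benzyloxy)-5-methoxyphenyl]-6-methoxy-4H-chromen-4-one
Product: 19 5,7-bis(benzyloxy)-2-[3,4-bis(benzyloxy)-5-methoxyphenyl]-8-bromo-6-methoxy-4H-chromen-4-one
Conditions: NBS (1.05 equiv), DMF, 0 °C to rt, dark
Reagents that add atoms: N-bromosuccinimide, O=C1CCC(=O)N1Br
Why: Electrophilic aromatic bromination; C8 is the only C–H of ring A, ortho to O1 and the C7 oxygen and para to the C5 oxygen, so it should be more nucleophilic than C3 or than C2'/C6' of ring B, which is conjugated to the electron-poor C2.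

Step 12
Reactants: 19 5,7-bis(benzyloxy)-2-[3,4-bis(benzyloxy)-5-methoxyphenyl]-8-bromo-6-methoxy-4H-chromen-4-one
Product: 20 5,7-bis(benzyloxy)-2-[3,4-bis(benzyloxy)-5-methoxyphenyl]-6,8-dimethoxy-4H-chromen-4-one
Conditions: NaOMe (excess), CuBr (0.2 equiv), DMF/MeOH, 110 °C
Reagents that add atoms: sodium methoxide, [Na+].[O-]C
Why: Ullmann-type copper-mediated methoxylation of an aryl bromide, a reaction established for 8-halo- and 6,8-dihaloflavones; benzyl and methyl ethers tolerate the alkoxide.

Step 13
Reactants: 20 5,7-bis(benzyloxy)-2-[3,4-bis(benzyloxy)-5-methoxyphenyl]-6,8-dimethoxy-4H-chromen-4-one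
Product: 21 5,7-dihydroxy-2-(3,4-dihydroxy-5-methoxyphenyl)-6,8-dimethoxy-4H-chromen-4-one
Conditions: H2 (1 atm), 10% Pd/C, THF/MeOH, rt
Reagents that add atoms: none
Why: Catalytic hydrogenolysis of four aryl benzyl ethers; methyl ethers are inert, and the C2–C3 double bond, part of a vinylogous ester conjugated to both rings, should be reduced far more slowly than the O-benzyl bonds are cleaved.

## Compound list

1 | 3,5-dihydroxy-4-methoxybenzoic acid | COc1c(O)cc(C(=O)O)cc1O | starting material
2 | benzyl 3,5-bis(benzyloxy)-4-methoxybenzoate | COc1c(OCc2ccccc2)cc(C(=O)OCc2ccccc2)cc1OCc1ccccc1 | intermediate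
3 | [3,5-bis(benzyloxy)-4-methoxyphenyl]methanol | COc1c(OCc2ccccc2)cc(CO)cc1OCc1ccccc1 | intermediate
4 | 3,5-bis(benzyloxy)-4-methoxybenzaldehyde | COc1c(OCc2ccccc2)cc(C=O)cc1OCc1ccccc1 | intermediate
5 | 3,5-bis(benzyloxy)-4-methoxyphenyl formate | COc1c(OCc2ccccc2)cc(OC=O)cc1OCc1ccccc1 | intermediate
6 | 3,5-bis(benzyloxy)-4-methoxyphenol | COc1c(OCc2ccccc2)cc(O)cc1OCc1ccccc1 | intermediate
7 | 3,5-bis(benzyloxy)-2-bromo-4-methoxyphenol | COc1c(OCc2ccccc2)cc(O)c(Br)c1OCc1ccccc1 | intermediate
8 | [3,5-bis(benzyloxy)-2-bromo-4-methoxyphenoxy]trimethylsilane | COc1c(OCc2ccccc2)cc(O[Si](C)(C)C)c(Br)c1OCc1ccccc1 | intermediate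
9 | lithium 3,5-bis(benzyloxy)-4-methoxy-2-(trimethylsilyl)phenoxide | COc1c(OCc2ccccc2)cc([O-])c([Si](C)(C)C)c1OCc1ccccc1.[Li+] | intermediate
10 | 3,5-bis(benzyloxy)-4-methoxy-2-(trimethylsilyl)phenyl trifluoromethanesulfonate | COc1c(OCc2ccccc2)cc(OS(=O)(=O)C(F)(F)F)c([Si](C)(C)C)c1OCc1ccccc1 | intermediate
11 | 3,4-dihydroxy-5-methoxybenzaldehyde | COc1cc(C=O)cc(O)c1O | starting material
12 | 3,4-bis(benzyloxy)-5-methoxybenzaldehyde | COc1cc(C=O)cc(OCc2ccccc2)c1OCc1ccccc1 | intermediate
13 | 1,2-bis(benzyloxy)-5-(2,2-dibromoethenyl)-3-methoxybenzene | COc1cc(C=C(Br)Br)cc(OCc2ccccc2)c1OCc1ccccc1 | intermediate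
14 | lithium [3,4-bis(benzyloxy)-5-methoxyphenyl]ethynide | COc1cc(C#[C-])cc(OCc2ccccc2)c1OCc1ccccc1.[Li+] | intermediate
15 | 3-[3,4-bis(benzyloxy)-5-methoxyphenyl]prop-2-ynoic acid | COc1cc(C#CC(=O)O)cc(OCc2ccccc2)c1OCc1ccccc1 | intermediate
16 | 3,5-bis(benzyloxy)-4-methoxybenzyne (aryne bond between the former C–OTf and C–Si carbons) | COC1=C(OCc2ccccc2)C#CC=C1OCc1ccccc1 | intermediate
17 | caesium 3,5-bis(benzyloxy)-2-{3-[3,4-bis(benzyloxy)-5-methoxyphenyl]prop-2-ynoyl}-4-methoxyphenoxide | COc1cc(C#CC(=O)c2c([O-])cc(OCc3ccccc3)c(OC)c2OCc2ccccc2)cc(OCc2ccccc2)c1OCc1ccccc1.[Cs+] | intermediate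
18 | 5,7-bis(benzyloxy)-2-[3,4-bis(benzyloxy)-5-methoxyphenyl]-6-methoxy-4H-chromen-4-one | COc1cc(-c2cc(=O)c3c(OCc4ccccc4)c(OC)c(OCc4ccccc4)cc3o2)cc(OCc2ccccc2)c1OCc1ccccc1 | intermediate
19 | 5,7-bis(benzyloxy)-2-[3,4-bis(benzyloxy)-5-methoxyphenyl]-8-bromo-6-methoxy-4H-chromen-4-one | COc1cc(-c2cc(=O)c3c(OCc4ccccc4)c(OC)c(OCc4ccccc4)c(Br)c3o2)cc(OCc2ccccc2)c1OCc1ccccc1 | intermediate
20 | 5,7-bis(benzyloxy)-2-[3,4-bis(benzyloxy)-5-methoxyphenyl]-6,8-dimethoxy-4H-chromen-4-one | COc1cc(-c2cc(=O)c3c(OCc4ccccc4)c(OC)c(OCc4ccccc4)c(OC)c3o2)cc(OCc2ccccc2)c1OCc1ccccc1 | intermediate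
21 | 5,7-dihydroxy-2-(3,4-dihydroxy-5-methoxyphenyl)-6,8-dimethoxy-4H-chromen-4-one (5,7,3',4'-tetrahydroxy-6,8,5'-trimethoxyflavone) | COc1cc(-c2cc(=O)c3c(O)c(OC)c(O)c(OC)c3o2)cc(O)c1O | target

## Step count and least certain steps

Total: 13 steps. Longest linear sequence: 10 steps (steps 1 to 6 and 10 to 13). The ring B branch (steps 7 to 9) joins at step 10.

**Step 10 (key step).** Three processes are the most likely failures. The aryl anion may be protonated before it transfers the acyl group, so the reaction stops at simple O-arylation of the acid. The propiolate may lose carbon dioxide at 125 °C. Phenoxide 17 may close in the 5-exo sense, or capture a second aryne. The fallback makes the same bonds by polar organometallic chemistry. It sets out from 7 and 15 and returns at 18. Phenol 7 would be protected with MOMCl and iPr2NEt as 1,3-bis(benzyloxy)-4-bromo-2-methoxy-5-(methoxymethoxy)benzene F1. Acid 15 would be converted with MeNHOMe·HCl and a carbodiimide into 3-[3,4-bis(benzyloxy)-5-methoxyphenyl]-N-methoxy-N-methylprop-2-ynamide F2. Bromine–lithium exchange on F1 with n-BuLi at −78 °C and addition to F2 should give the protected ynone 1-[2,4-bis(benzyloxy)-3-methoxy-6-(methoxymethoxy)phenyl]-3-[3,4-bis(benzyloxy)-5-methoxyphenyl]prop-2-yn-1-one F3. HCl in MeOH would free the phenol 1-[2,4-bis(benzyloxy)-6-hydroxy-3-methoxyphenyl]-3-[3,4-bis(benzyloxy)-5-methoxyphenyl]prop-2-yn-1-one F4. Cs2CO3 in DMF would close it through 17 to 18.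

**Step 6.** The silyl shift may be incomplete. The aryllithium may deprotonate the neighbouring benzyl ether. The electron-rich arylsilane may lose silicon to acid formed during triflation with Tf2O. The fallback installs silicon by directed ortho-metalation and forms the triflate under amine base. It sets out from 6 and returns at 10. Phenol 6 and isopropyl isocyanate would give 3,5-bis(benzyloxy)-4-methoxyphenyl propan-2-ylcarbamate F5. N-silylation in the flask, lithiation with n-BuLi and TMEDA at −78 °C between the carbamate and the benzyloxy group, and quenching with TMSCl would give 3,5-bis(benzyloxy)-4-methoxy-2-(trimethylsilyl)phenyl propan-2-ylcarbamate F6. DBU and Et2NH in MeCN would cleave the carbamate to 3,5-bis(benzyloxy)-4-methoxy-2-(trimethylsilyl)phenol F7, and PhNTf2 would convert this into 10.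

**Step 11.** Site selectivity may be poor, with bromine entering C3 or ring B as well as C8. The fallback raises the bias for C8 by freeing the C5 hydroxyl, which is para to C8. It sets out from 18 and returns at 21. BCl3 (1 equiv, CH2Cl2, −78 °C) would cleave only the benzyl ether peri to the carbonyl, giving 7-(benzyloxy)-2-[3,4-bis(benzyloxy)-5-methoxyphenyl]-5-hydroxy-6-methoxy-4H-chromen-4-one F8. NBS would then give 7-(benzyloxy)-2-[3,4-bis(benzyloxy)-5-methoxyphenyl]-8-bromo-5-hydroxy-6-methoxy-4H-chromen-4-one F9. NaOMe with CuBr would give 7-(benzyloxy)-2-[3,4-bis(benzyloxy)-5-methoxyphenyl]-5-hydroxy-6,8-dimethoxy-4H-chromen-4-one F10, identical with A6. Hydrogenolysis of its three benzyl ethers would give 21.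

**Step 12.** Reductive loss of bromine may compete with C–O bond formation, and methoxide at 110 °C may attack C2 and open ring C. The fallback reaches the C8 oxygen through boron. It sets out from 19 and returns at 20. Miyaura borylation (B2pin2, Pd(dppf)Cl2, KOAc, dioxane, 90 °C) would give 5,7-bis(benzyloxy)-2-[3,4-bis(benzyloxy)-5-methoxyphenyl]-6-methoxy-8-(4,4,5,5-tetramethyl-1,3,2-dioxaborolan-2-yl)-4H-chromen-4-one F11. Oxidation with H2O2 and NaHCO3 would give 5,7-bis(benzyloxy)-2-[3,4-bis(benzyloxy)-5-methoxyphenyl]-8-hydroxy-6-methoxy-4H-chromen-4-one F12. MeI and K2CO3 in DMF would then give 20.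

**Step 13.** The C2–C3 double bond may be over-reduced, and cleavage may stall as partly debenzylated material loses solubility. The product catechol may oxidise in air during work-up. The fallback replaces reduction by Lewis acid dealkylation. It sets out from 20 and returns at 21: BCl3 with pentamethylbenzene as cation scavenger in CH2Cl2 at −78 °C, quenched cold so that the methyl ethers beside the freed hydroxyls are not attacked. It makes no new compound.

## Further compounds

F1 | step 10 | 1,3-bis(benzyloxy)-4-bromo-2-methoxy-5-(methoxymethoxy)benzene | COCOc1cc(OCc2ccccc2)c(OC)c(OCc2ccccc2)c1Br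
F2 | step 10 | 3-[3,4-bis(benzyloxy)-5-methoxyphenyl]-N-methoxy-N-methylprop-2-ynamide | COc1cc(C#CC(=O)N(C)OC)cc(OCc2ccccc2)c1OCc1ccccc1
F3 | step 10 | 1-[2,4-bis(benzyloxy)-3-methoxy-6-(methoxymethoxy)phenyl]-3-[3,4-bis(benzyloxy)-5-methoxyphenyl]prop-2-yn-1-one | COCOc1cc(OCc2ccccc2)c(OC)c(OCc2ccccc2)c1C(=O)C#Cc1cc(OC)c(OCc2ccccc2)c(OCc2ccccc2)c1
F4 | step 10 | 1-[2,4-bis(benzyloxy)-6-hydroxy-3-methoxyphenyl]-3-[3,4-bis(benzyloxy)-5-methoxyphenyl]prop-2-yn-1-one | Oc1cc(OCc2ccccc2)c(OC)c(OCc2ccccc2)c1C(=O)C#Cc1cc(OC)c(OCc2ccccc2)c(OCc2ccccc2)c1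
F5 | step 6 | 3,5-bis(benzyloxy)-4-methoxyphenyl propan-2-ylcarbamate | COc1c(OCc2ccccc2)cc(OC(=O)NC(C)C)cc1OCc1ccccc1
F6 | step 6 | 3,5-bis(benzyloxy)-4-methoxy-2-(trimethylsilyl)phenyl propan-2-ylcarbamate | COc1c(OCc2ccccc2)cc(OC(=O)NC(C)C)c([Si](C)(C)C)c1OCc1ccccc1
F7 | step 6 | 3,5-bis(benzyloxy)-4-methoxy-2-(trimethylsilyl)phenol | COc1c(OCc2ccccc2)cc(O)c([Si](C)(C)C)c1OCc1ccccc1
F8 | step 11 | 7-(benzyloxy)-2-[3,4-bis(benzyloxy)-5-methoxyphenyl]-5-hydroxy-6-methoxy-4H-chromen-4-one | COc1cc(-c2cc(=O)c3c(O)c(OC)c(OCc4ccccc4)cc3o2)cc(OCc2ccccc2)c1OCc1ccccc1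
F9 | step 11 | 7-(benzyloxy)-2-[3,4-bis(benzyloxy)-5-methoxyphenyl]-8-bromo-5-hydroxy-6-methoxy-4H-chromen-4-one | COc1cc(-c2cc(=O)c3c(O)c(OC)c(OCc4ccccc4)c(Br)c3o2)cc(OCc2ccccc2)c1OCc1ccccc1
F10 | step 11 | 7-(benzyloxy)-2-[3,4-bis(benzyloxy)-5-methoxyphenyl]-5-hydroxy-6,8-dimethoxy-4H-chromen-4-one | COc1cc(-c2cc(=O)c3c(O)c(OC)c(OCc4ccccc4)c(OC)c3o2)cc(OCc2ccccc2)c1OCc1ccccc1
F11 | step 12 | 5,7-bis(benzyloxy)-2-[3,4-bis(benzyloxy)-5-methoxyphenyl]-6-methoxy-8-(4,4,5,5-tetramethyl-1,3,2-dioxaborolan-2-yl)-4H-chromen-4-one | COc1cc(-c2cc(=O)c3c(OCc4ccccc4)c(OC)c(OCc4ccccc4)c(B4OC(C)(C)C(C)(C)O4)c3o2)cc(OCc2ccccc2)c1OCc1ccccc1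
F12 | step 12 | 5,7-bis(benzyloxy)-2-[3,4-bis(benzyloxy)-5-methoxyphenyl]-8-hydroxy-6-methoxy-4H-chromen-4-one | COc1cc(-c2cc(=O)c3c(OCc4ccccc4)c(OC)c(OCc4ccccc4)c(O)c3o2)cc(OCc2ccccc2)c1OCc1ccccc1
F0 | step 13 | none | none
A1 | alternative 1 | 2-[3,4-bis(benzyloxy)-5-methoxyphenyl]-5,7-dihydroxy-6,8-dimethoxy-4H-chromen-4-one (3',4'-bis(benzyloxy)-5,7-dihydroxy-6,8,5'-trimethoxyflavone) | COc1cc(-c2cc(=O)c3c(O)c(OC)c(O)c(OC)c3o2)cc(OCc2ccccc2)c1OCc1ccccc1
A2 | alternative 1 | methyl 6-[3,4-bis(benzyloxy)-5-methoxyphenyl]-2-(1,3-dimethoxy-2-oxopropyl)-4-oxo-4H-pyran-3-carboxylate (racemic) | COCC(=O)C(OC)c1oc(-c2cc(OC)c(OCc3ccccc3)c(OCc3ccccc3)c2)cc(=O)c1C(=O)OC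
A3 | alternative 2 | 5,7-bis(benzyloxy)-2-[3,4-bis(benzyloxy)-5-methoxyphenyl]-6,8-dimethoxy-4H-chromen-4-one (5,7,3',4'-tetrakis(benzyloxy)-6,8,5'-trimethoxyflavone) | COc1cc(-c2cc(=O)c3c(OCc4ccccc4)c(OC)c(OCc4ccccc4)c(OC)c3o2)cc(OCc2ccccc2)c1OCc1ccccc1
A4 | alternative 2 | 2-[3,4-bis(benzyloxy)-5-methoxyphenyl]-5,7-difluoro-6,8-dimethoxy-4H-chromen-4-one | COc1cc(-c2cc(=O)c3c(F)c(OC)c(F)c(OC)c3o2)cc(OCc2ccccc2)c1OCc1ccccc1
A5 | alternative 2 | sodium benzyl oxide (sodium phenylmethanolate) | [Na+].[O-]Cc1ccccc1
A6 | alternative 3 | 7-(benzyloxy)-2-[3,4-bis(benzyloxy)-5-methoxyphenyl]-5-hydroxy-6,8-dimethoxy-4H-chromen-4-one (7,3',4'-tris(benzyloxy)-5-hydroxy-6,8,5'-trimethoxyflavone) | COc1cc(-c2cc(=O)c3c(O)c(OC)c(OCc4ccccc4)c(OC)c3o2)cc(OCc2ccccc2)c1OCc1ccccc1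
A7 | alternative 3 | 5-(benzyloxy)-2-iodo-4,6-dimethoxybenzene-1,3-diol | COc1c(O)c(I)c(O)c(OC)c1OCc1ccccc1
A8 | alternative 3 | 1,2-bis(benzyloxy)-5-ethynyl-3-methoxybenzene | C#Cc1cc(OC)c(OCc2ccccc2)c(OCc2ccccc2)c1
A9 | alternative 3 | carbon monoxide | [C-]#[O+]
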